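All runs come from a simulation for substances that don't exist, noise included.

**The plateau.** Take the ochre and red runs, which carry less free catalyst than the flask and the same other charges, and count what is left before what is made.

| setting | ochre | red | flask |
|---|---|---|---|
| substrate | 1.5 M | 1.5 M | 1.5 M |
| partner | 1.05 equiv | 1.05 equiv | 1.05 equiv |
| free catalyst | 7.5 mol% | 11 mol% | 15 mol% |
| second catalyst | 0.69 mol% | 0.69 mol% | 0.69 mol% |
| remark | run made earlier | run made earlier |  |
| time |  |  | 5.0 h |

| run | time / h | uncatalysed product / % | target / % |
|---|---|---|---|
| ochre | 0.667 | 10.2 | 82.2 |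
| ochre | 2.00 | 11.0 | 87.2 |
| ochre | 3.00 | 11.0 | 86.7 |
| ochre | 5.00 | 11.9 | 86.9 |
| red | 0.667 | 9.4 | 83.9 |
| red | 2.00 | 9.7 | 88.1 |
| red | 3.00 | 9.6 | 88.3 |
| red | 5.00 | 9.7 | 88.2 |

(scatter of a reading: 0.5 percentage points)

- ratio of uncatalysed product to target at 12 s
- ratio of uncatalysed product to target at 5.0 h
- which of uncatalysed product and target there is more of at 5.0 h

- the numbers in the tables scatter with a standard deviation of 0.5 percentage points
- a reading or a percentage of target counts all its forms, free or not

At 5.00 h the two readings leave 1.20% of the substrate uncounted in ochre and 2.10% in red, a small fraction as read in either run. We therefore average from 2.00 h on and get a side ratio (the inverse of the selectivity) of 0.130 for ochre and 0.110 for red.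

**The bracket.** The ratio read higher in ochre than in red, so we take red's value as the ceiling for the flask, which is charged with more free catalyst than red. Strict proportion to the inverse loading gives the floor, 0.0804, though red stayed higher than that rule predicts from ochre. To tighten it, we define the loading slope, the gain in side ratio per unit of inverse loading, which the two runs put at 0.00481. Carried to the flask, it gives 0.0980 at 5.0 h. For 12 s we commit to no number, since the earliest reading stands at 0.667 h.

**Forecast and result.** The forecast gives 0.097 at 5.0 h, inside our bracket, and 0.04 at 12 s, holding that “selectivity is best at the very start, when all catalyst is free”. The flask gives 0.419 at 12 s and 0.102 at 5.0 h, with 90.1% target, bound forms counted, against 9.17% uncatalysed product.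

    partner + catalyst intermediate → second catalyst + target (k = 0.260 L mol⁻¹ s⁻¹)
    second catalyst + target ⇌ idle complex (K = 350 L mol⁻¹, k = 0.0820 L mol⁻¹ s⁻¹)
    second catalyst + open intermediate ⇌ catalyst intermediate (K = 300 L mol⁻¹, k = 50.0 L mol⁻¹ s⁻¹)
    substrate + free catalyst ⇌ free catalyst + open intermediate (K = 3.00, k = 0.100 L mol⁻¹ s⁻¹)
    substrate + partner → uncatalysed product (k = 7.20 × 10⁻⁴ L mol⁻¹ s⁻¹)

**The neighbour.** On this flask the reckoning from the loading slope stands lower than the result by 0.00400. We now carry it to the neighbour charged with 6 mol% of free catalyst, all else held, where it gives 0.146. That neighbour gives 0.142, lower than the reckoning by 0.00400, and ends with 12.3% uncatalysed product.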